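I decided to follow one number through this flask: how strongly the reagent tips the split of starting material between target and side product. As a working picture, target costs one reagent and side product costs none.

all flasks: starting material 0.20 M; free catalyst 0.10 mM; second catalyst 0.40 mM

| charge | reagent | remark | time |
|---|---|---|---|
| autumn | 0.24 M | the very flask that is asked about, followed so far |  |
| noon | 0.36 M | run made earlier |  |
| flask | 0.240 M |  | 40 h |

- autumn (time / h: target / %, side product / %): 1.33: 41, 50; 4.00: 44, 55; 8.00: 44, 55; 10.0: 47, 57; 15.0: 45, 57; 20.0: 43, 54
- noon (time / h: target / %, side product / %): 2.50: 56, 44; 5.00: 55, 43; 8.00: 53, 47; 10.0: 54, 45; 12.0: 53, 44; 15.0: 57, 42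

(readings scatter by 1.5 percentage points)



1. ratio of target to side product at 12 min
2. ratio of target to side product at 40 h
3. which of target and side product there is more of at 40 h

The noon run supplied the number. Its mean readings were 54.7% target and 44.2% side product, a ratio of 1.24. I replaced the falling reagent curve by the mean of its charge and end value, 0.305 M. The ratio per mean reagent, a selectivity factor at these catalyst charges and a reading with the scatter of those runs, was 4.05 L mol⁻¹.

I then built up the autumn flask. With the reagent held at its charge:

ratio = 0.973

I used this for 12 min, assuming the reagent still stood near its charge. Letting reagent fall gave a target share of 49.3%, and so: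

ratio = 0.773

That lowered the target share to 43.6%, and feeding this back gave:

ratio = 0.796

This was my figure for 40 h, with side product ahead. Integrating my working picture exactly needs the logarithmic mean of the reagent, and my straight mean differs from it by 1.69%, which I accepted.

The forecast gave 1.2 at 12 min, above my figure, and 0.8 at 40 h with side product ahead, saying that the rise of the ratio with reagent charge “suggests the target route has a higher order in reagent”.

The flask gave 0.979 and 0.805, with side product ahead.

    reagent + second catalyst + intermediate → second catalyst + target (k = 3.71 L² mol⁻² s⁻¹)
    intermediate → side product (k = 3.54 × 10⁻⁴ s⁻¹)
    starting material + free catalyst → free catalyst + intermediate (k = 10.9 L mol⁻¹ s⁻¹)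

Starting material passed into intermediate, and 100% of that step's turnover lay behind it after 8.00 h. By 4.00 h starting material stood at 0% and intermediate at 0.0444%, while target held 44.6% and side product 55.4%, the same as at 40 h. With reagent ending at 62.8% of its charge, 4.05 L mol⁻¹ times the mean reagent gives 0.792. For the neighbour charged with 0.60 M of reagent, 4.05 L mol⁻¹ times that flask's mean reagent gives 2.15, and that flask stood at 2.21.

(All runs were generated by integration from invented constants, noise included.)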